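Which peak is left over at work-up in these flasks, and how large is it?

    catalyst intermediate C ⇌ catalyst intermediate D (K1 = 3.1, k1 = 160 h⁻¹)
    catalyst intermediate B → by-product + catalyst intermediate C (k2 = 310 h⁻¹)
    substrate + catalyst intermediate A → catalyst intermediate B (k3 = 40000 L mol⁻¹ h⁻¹)
    catalyst intermediate D → free catalyst + product (k4 = 990 h⁻¹)
    reagent + free catalyst → catalyst intermediate A (k5 = 15000 L mol⁻¹ h⁻¹)

all flasks: free catalyst 0.05 mol%

| flask | substrate | reagent | time | remark |
|---|---|---|---|---|
| autumn | 0.30 M | 0.500 equiv | 30 h | everything together in a closed stirred flask, run for 30 h |
| dawn | 0.30 M (fed, over 30.0 h) | 0.500 equiv | 30 h | a stirred flask in which substrate is dosed at a steady rate over 30.0 h without added volume, worked up at 30 h |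
| winter | 0.30 M | 0.500 equiv |  | a single well-mixed tank run continuously and read at steady state, 30 h in it on average |
| dusk | 0.30 M | 0.500 equiv (fed, over 30.0 h) | 30 h | a stirred flask in which reagent is dosed at a steady rate over 30.0 h without added volume, worked up at 30 h |

1. the set-up with the highest amount of product at the outlet or at the end, in percent of the substrate put in ("none" if the first two lie within 2 percentage points) (autumn / dawn / winter / dusk / none)
2. amount of product at the outlet or at the end, in percent of the substrate put in, autumn
3. amount of product at the outlet or at the end, in percent of the substrate put in, dawn
4. amount of product at the outlet or at the end, in percent of the substrate put in, winter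
5. amount of product at the outlet or at the end, in percent of the substrate put in, dusk

- the stated concentrations are those of everything mixed, before any reaction; amounts are the same in each set-up
- the feed brings no volume worth counting
- run time (autumn): 30 h

Does reagent get lost on the way round? I follow one molecule through the cycle: reagent turns free catalyst into catalyst intermediate A, substrate joins to give catalyst intermediate B, and by-product leaves to give catalyst intermediate C, then catalyst intermediate D. The one fork stands at catalyst intermediate D, which goes on to product with a chance of 95.0%. The other branch leads back to catalyst intermediate C and so to the same fork. One reagent therefore gives one product, reagent is the limiting reagent, and the ceiling is 50.0% of the substrate, with the rest of the substrate as the leftover peak.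

Is the cycle quick enough to reach that ceiling? A passage from catalyst intermediate B to product, returns counted and waits for reagent and substrate not, takes 38.9 s. Each catalyst must turn over 1000 times in 30.0 h, which allows 108 s per turnover.

The turnover margin, time allowed per turnover over time per passage, is 2.77. The time allowed is longer than the time per passage, so with the waits for reagent and substrate left aside I commit to the ceiling for autumn and dawn. For winter and dusk I take the ceiling as an upper limit and give no number of my own, so my reckoning stops here.

The forecast gives 50% for autumn, 50% for dawn, 48.9% for winter and 48.8% for dusk, hence none, and says “the batch and substrate-dosed runs both finish at the cap and tie”.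

The simulation gives 50.0%, 50.0%, 48.9% and 48.8%, hence none.

Read inversely, the margin says that 36.0% of the catalyst stands as catalyst intermediates B, C and D while the dusk flask keeps pace with its dosing. At the end of dusk, those forms together hold 36.0% of the catalyst, close to that figure, beside 0.543% as catalyst intermediate A and 63.4% free.

For the neighbour with 0.850 equiv of reagent, otherwise autumn, the ceiling is 85.0% and the margin over 30 h is 1.63, still above one, so I expect the ceiling. That flask gives 85.0%, with 15% of the substrate left over.

The rate constants are assumed; no experiment stands behind them.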